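**Retrosynthetic overview**
1. The target is PGE2 1,15-lactone 11-acetate (8R,11R,12R,15S; 5Z,13E, prostaglandin numbering); the acetate is put on last, from an 11-O-TBS ether.
2. The 5Z olefin of the 13-membered lactone comes from semi-hydrogenation of a cycloalkyne, itself closed by ring-closing alkyne metathesis (C5–C6) of a diyne ester.
3. The diyne ester comes from esterifying the C15 alcohol with hept-5-ynoic acid after selective removal of a C15 TES ether.
4. The cyclopentanone with both side chains comes from a one-pot three-component coupling of (R)-4-silyloxycyclopentenone, an (S,E)-alkenyl zincate made from (S)-oct-1-yn-3-ol, and 1-iodobut-2-yne (C12–C13 and C7–C8 bonds).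
5. Ring order: the five-membered ring is bought; the 13-membered lactone is the only ring formed (step 7).

Assumption: prostaglandins themselves (PGE2 and the like) are not treated as starting materials; (S)-oct-1-yn-3-ol, (R)-4-(tert-butyldimethylsilyloxy)cyclopent-2-en-1-one, 1-bromobut-2-yne and hept-5-ynoic acid are bought.

**Route**

Step 1
Reactants: 1 (S)-oct-1-yn-3-ol
Product: 2 (S)-triethyl(oct-1-yn-3-yloxy)silane
Conditions: TESCl, imidazole, CH2Cl2, 0 °C to rt
Reagents that add atoms: chlorotriethylsilane (TESCl), CC[Si](Cl)(CC)CC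
Why: Imidazole-promoted silyl ether formation masks the C15 hydroxyl with a group that can later be removed beside a TBS ether, and the S centre is not touched.

Step 2
Reactants: 2 (S)-triethyl(oct-1-yn-3-yloxy)silane
Product: 4 triethyl{[(1E,3S)-1-iodooct-1-en-3-yl]oxy}silane, via alkenylzirconocene chloride 3 (not isolated)
Conditions: Cp2Zr(H)Cl, THF, rt, dark; then I2, THF, 0 °C; aq Na2S2O3
Reagents that add atoms: iodine, [I][I]
Why: Schwartz hydrozirconation adds Zr–H syn across the terminal alkyne with zirconium on the terminal carbon, and iodinolysis with retention gives the E-alkenyl iodide only.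

Step 3
Reactants: 5 1-bromobut-2-yne
Product: 6 1-iodobut-2-yne
Conditions: sodium iodide, acetone, rt, dark
Reagents that add atoms: sodium iodide, [Na+].[I-]
Why: Finkelstein halide exchange (SN2) is driven by precipitation of sodium bromide and gives the more reactive propargylic iodide needed for enolate trapping.

Step 4
Reactants: 4 triethyl{[(1E,3S)-1-iodooct-1-en-3-yl]oxy}silane; 6 1-iodobut-2-yne; 7 (R)-4-[(tert-butyldimethylsilyl)oxy]cyclopent-2-en-1-one
Product: 11 (2R,3R,4R)-2-(but-2-yn-1-yl)-4-[(tert-butyldimethylsilyl)oxy]-3-[(1E,3S)-3-(triethylsilyloxy)oct-1-en-1-yl]cyclopentan-1-one, via alkenyllithium 8 (not isolated), via lithium alkenyl(dimethyl)zincate 9 (not isolated), via zinc enolate 10 (not isolated)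
Conditions: 4, t-BuLi (2 equiv), Et2O, −78 °C; Me2Zn, THF, −78 to 0 °C; 7, THF, −78 °C; HMPA, 6, −78 to −40 °C; aq NH4Cl
Reagents that add atoms: none
Why: In this Noyori-type three-component coupling the alkenyl group of the mixed zincate adds 1,4 anti to the C4 silyloxy group (sets ring C3 = C12), and the enolate is then alkylated by the propargylic iodide anti to the new C3 substituent (sets ring C2 = C8), giving the all-trans pattern.

Step 5
Reactants: 11 (2R,3R,4R)-2-(but-2-yn-1-yl)-4-[(tert-butyldimethylsilyl)oxy]-3-[(1E,3S)-3-(triethylsilyloxy)oct-1-en-1-yl]cyclopentan-1-one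
Product: 12 (2R,3R,4R)-2-(but-2-yn-1-yl)-4-[(tert-butyldimethylsilyl)oxy]-3-[(1E,3S)-3-hydroxyoct-1-en-1-yl]cyclopentan-1-one
Conditions: AcOH/THF/H2O (3:1:1), rt
Reagents that add atoms: none
Why: Mild acid solvolysis cleaves the more labile triethylsilyl ether much faster than the bulkier secondary TBS ether and does not disturb the β-silyloxy ketone.

Step 6
Reactants: 12 (2R,3R,4R)-2-(but-2-yn-1-yl)-4-[(tert-butyldimethylsilyl)oxy]-3-[(1E,3S)-3-hydroxyoct-1-en-1-yl]cyclopentan-1-one; 13 hept-5-ynoic acid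
Product: 15 (1E,3S)-1-{(1R,2R,5R)-2-(but-2-yn-1-yl)-5-[(tert-butyldimethylsilyl)oxy]-3-oxocyclopentyl}oct-1-en-3-yl hept-5-ynoate, via O-acylisourea 14 (not isolated)
Conditions: DCC, DMAP (cat.), CH2Cl2, 0 °C to rt
Reagents that add atoms: none
Why: Steglich esterification acylates the allylic C15 alcohol without breaking its C–O bond, so the 15S configuration is retained.

Step 7
Reactants: 15 (1E,3S)-1-{(1R,2R,5R)-2-(but-2-yn-1-yl)-5-[(tert-butyldimethylsilyl)oxy]-3-oxocyclopentyl}oct-1-en-3-yl hept-5-ynoate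
Product: 16 5,6-didehydro-PGE2 1,15-lactone 11-O-TBS ether (13-membered cycloalkyne lactone; 8R,11R,12R,15S; 13E)
Conditions: Mo(≡C-C6H4-4-OMe)(OSiPh3)3 (5 mol%), 5 Å molecular sieves, toluene (0.002 M), rt to 60 °C
Reagents that add atoms: none
Why: Ring-closing alkyne metathesis joins the two methyl-capped alkynes with loss of but-2-yne (taken up by the sieves), and the molybdenum alkylidyne leaves the E-olefin, ketone, ester and silyl ether alone.

Step 8
Reactants: 16 5,6-didehydro-PGE2 1,15-lactone 11-O-TBS ether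
Product: 17 PGE2 1,15-lactone 11-O-TBS ether (5Z,13E; 8R,11R,12R,15S)
Conditions: H2 (1 atm), Pd on CaCO3 poisoned with Pb(OAc)2, quinoline, EtOAc, rt
Reagents that add atoms: none
Why: Lindlar semi-hydrogenation delivers H2 syn to the ring alkyne to give the 5Z olefin, while the disubstituted 13E olefin is not reduced on the poisoned catalyst.

Step 9
Reactants: 17 PGE2 1,15-lactone 11-O-TBS ether
Product: 18 PGE2 1,15-lactone (5Z,13E; 8R,11R,12R,15S)
Conditions: HF·pyridine, MeCN, 0 °C
Reagents that add atoms: none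
Why: Fluoride-driven desilylation under weakly acidic, non-basic conditions frees the 11-hydroxyl without β-elimination of the aldol unit or opening of the lactone.

Step 10
Reactants: 18 PGE2 1,15-lactone
Product: 19 PGE2 1,15-lactone 11-acetate, (5Z,8R,11R,12R,13E,15S)-11-acetoxy-9-oxoprosta-5,13-dien-1,15-olide
Conditions: Ac2O, pyridine, 0 °C to rt
Reagents that add atoms: acetic anhydride, CC(=O)OC(C)=O
Why: O-Acetylation (nucleophilic acyl substitution at the anhydride) of the only free hydroxyl proceeds with retention at C11, and the weak base at low temperature limits elimination to the enone.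

**Compound list**

1 | (S)-oct-1-yn-3-ol | CCCCC[C@H](O)C#C | starting material
2 | (S)-triethyl(oct-1-yn-3-yloxy)silane | CCCCC[C@H](O[Si](CC)(CC)CC)C#C | intermediate
3 | chlorobis(cyclopentadienyl)[(1E,3S)-3-(triethylsilyloxy)oct-1-en-1-yl]zirconium | CCCCC[C@H](O[Si](CC)(CC)CC)/C=C/[Zr](Cl)(C1C=CC=C1)C1C=CC=C1 | intermediate
4 | triethyl{[(1E,3S)-1-iodooct-1-en-3-yl]oxy}silane | CCCCC[C@H](O[Si](CC)(CC)CC)/C=C/I | intermediate
5 | 1-bromobut-2-yne | CC#CCBr | starting material
6 | 1-iodobut-2-yne | CC#CCI | intermediate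
7 | (R)-4-[(tert-butyldimethylsilyl)oxy]cyclopent-2-en-1-one | O=C1C=C[C@H](O[Si](C)(C)C(C)(C)C)C1 | starting material
8 | (1E,3S)-3-(triethylsilyloxy)oct-1-en-1-yllithium | CCCCC[C@H](O[Si](CC)(CC)CC)/C=C/[Li] | intermediate
9 | lithium dimethyl[(1E,3S)-3-(triethylsilyloxy)oct-1-en-1-yl]zincate | [Li+].CCCCC[C@H](O[Si](CC)(CC)CC)/C=C/[Zn-](C)C | intermediate
10 | lithium dimethylzincate enolate (C1–C2) of (3R,4R)-4-[(tert-butyldimethylsilyl)oxy]-3-[(1E,3S)-3-(triethylsilyloxy)oct-1-en-1-yl]cyclopentanone | [Li+].CCCCC[C@H](O[Si](CC)(CC)CC)/C=C/[C@H]1[C@H](O[Si](C)(C)C(C)(C)C)CC(O[Zn-](C)C)=C1 | intermediate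
11 | (2R,3R,4R)-2-(but-2-yn-1-yl)-4-[(tert-butyldimethylsilyl)oxy]-3-[(1E,3S)-3-(triethylsilyloxy)oct-1-en-1-yl]cyclopentan-1-one | CCCCC[C@H](O[Si](CC)(CC)CC)/C=C/[C@H]1[C@H](O[Si](C)(C)C(C)(C)C)CC(=O)[C@@H]1CC#CC | intermediate
12 | (2R,3R,4R)-2-(but-2-yn-1-yl)-4-[(tert-butyldimethylsilyl)oxy]-3-[(1E,3S)-3-hydroxyoct-1-en-1-yl]cyclopentan-1-one | CCCCC[C@H](O)/C=C/[C@H]1[C@H](O[Si](C)(C)C(C)(C)C)CC(=O)[C@@H]1CC#CC | intermediate
13 | hept-5-ynoic acid | CC#CCCCC(=O)O | starting material
14 | O-(hept-5-ynoyl)-N,N'-dicyclohexylisourea | CC#CCCCC(=O)OC(=NC1CCCCC1)NC1CCCCC1 | intermediate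
15 | (1E,3S)-1-{(1R,2R,5R)-2-(but-2-yn-1-yl)-5-[(tert-butyldimethylsilyl)oxy]-3-oxocyclopentyl}oct-1-en-3-yl hept-5-ynoate | CCCCC[C@H](OC(=O)CCCC#CC)/C=C/[C@H]1[C@H](O[Si](C)(C)C(C)(C)C)CC(=O)[C@@H]1CC#CC | intermediate
16 | 5,6-didehydro-PGE2 1,15-lactone 11-O-TBS ether (8R,11R,12R,15S; 13E) | CCCCC[C@H]1/C=C/[C@H]2[C@H](O[Si](C)(C)C(C)(C)C)CC(=O)[C@@H]2CC#CCCCC(=O)O1 | intermediate
17 | PGE2 1,15-lactone 11-O-TBS ether (8R,11R,12R,15S; 5Z,13E) | CCCCC[C@H]1/C=C/[C@H]2[C@H](O[Si](C)(C)C(C)(C)C)CC(=O)[C@@H]2C/C=C\CCCC(=O)O1 | intermediate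
18 | PGE2 1,15-lactone (8R,11R,12R,15S; 5Z,13E) | CCCCC[C@H]1/C=C/[C@H]2[C@H](O)CC(=O)[C@@H]2C/C=C\CCCC(=O)O1 | intermediate
19 | PGE2 1,15-lactone 11-acetate, (5Z,8R,11R,12R,13E,15S)-11-acetoxy-9-oxoprosta-5,13-dien-1,15-olide | CCCCC[C@H]1/C=C/[C@H]2[C@H](OC(C)=O)CC(=O)[C@@H]2C/C=C\CCCC(=O)O1 | target

**Step count and risks**

Total step count: 10. Longest linear sequence: 9 steps (1 → 2 → 4 → 11 → 12 → 15 → 16 → 17 → 18 → 19; step 3 is a side branch).

Most likely to fail, first: step 4. The alkylation of enolate 10 is slow and competes with enolate equilibration, loss of the β-silyloxy group and double alkylation. The fallback sets out from zinc enolate 10, made exactly as in step 4, and replaces the SN2 alkylation by an aldol reaction followed by radical deoxygenation. Enolate 10 is quenched at −78 °C with but-2-ynal (bought), which reacts far faster than an alkyl iodide, to give the carbinol-epimer mixture (2S,3R,4R)-4-[(tert-butyldimethylsilyl)oxy]-2-(1-hydroxybut-2-yn-1-yl)-3-[(1E,3S)-3-(triethylsilyloxy)oct-1-en-1-yl]cyclopentan-1-one F1. O-Phenyl chlorothionoformate, pyridine and catalytic DMAP in CH2Cl2 convert it into the O-phenyl thionocarbonate of that carbinol F2. Barton–McCombie deoxygenation with Bu3SnH and AIBN in toluene at 80 °C then removes the extra oxygen, and the route is rejoined at 11.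

Second: step 7. The strained 13-membered cycloalkyne may form slowly, giving oligomers or catalyst death at the ketone. The fallback sets out again from zinc enolate 10 and builds the 5Z olefin directly by olefin metathesis. The enolate is trapped with allyl iodide (bought; HMPA, −78 to −40 °C) to give (2R,3R,4R)-2-allyl-4-[(tert-butyldimethylsilyl)oxy]-3-[(1E,3S)-3-(triethylsilyloxy)oct-1-en-1-yl]cyclopentan-1-one F3. AcOH/THF/H2O removes the triethylsilyl group to give (2R,3R,4R)-2-allyl-4-[(tert-butyldimethylsilyl)oxy]-3-[(1E,3S)-3-hydroxyoct-1-en-1-yl]cyclopentan-1-one F4. DCC/DMAP esterification with hex-5-enoic acid (bought) gives (1E,3S)-1-{(1R,2R,5R)-2-allyl-5-[(tert-butyldimethylsilyl)oxy]-3-oxocyclopentyl}oct-1-en-3-yl hex-5-enoate F5. Z-selective ring-closing olefin metathesis then closes the 13-membered ring with loss of ethene. The catalyst is Ru(NO3)(=CH-C6H4-2-O-i-Pr)(NHC), where the NHC is 1-(2,6-diisopropylphenyl)-3-(adamant-1-yl)imidazolin-2-ylidene bound through the carbene carbon and one adamantyl carbon, used in 1,2-dichloroethane at 60 °C under high dilution. The route is rejoined at 17, so neither the alkyne metathesis nor the semi-hydrogenation is needed.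

Third: step 10. The β-acetoxy ketone can eliminate under base to the cyclopentenone, and the free aldol 18 is itself prone to dehydration. The fallback sets out from 17 and avoids both the free aldol and any base. Ac2O with catalytic Cu(OTf)2 in CH2Cl2 at 0 °C to rt exchanges the silyl ether directly for the acetate under Lewis-acid catalysis, with retention at C11, and the route is rejoined at 19. This way makes no new compound, entered below as none F0.

**Further compounds**

F1 | step 4 | (2S,3R,4R)-4-[(tert-butyldimethylsilyl)oxy]-2-(1-hydroxybut-2-yn-1-yl)-3-[(1E,3S)-3-(triethylsilyloxy)oct-1-en-1-yl]cyclopentan-1-one (carbinol epimers) | CCCCC[C@H](O[Si](CC)(CC)CC)/C=C/[C@H]1[C@H](O[Si](C)(C)C(C)(C)C)CC(=O)[C@@H]1C(O)C#CC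
F2 | step 4 | O-phenyl thionocarbonate of F1 at the side-chain carbinol | CCCCC[C@H](O[Si](CC)(CC)CC)/C=C/[C@H]1[C@H](O[Si](C)(C)C(C)(C)C)CC(=O)[C@@H]1C(OC(=S)Oc2ccccc2)C#CC
F3 | step 7 | (2R,3R,4R)-2-allyl-4-[(tert-butyldimethylsilyl)oxy]-3-[(1E,3S)-3-(triethylsilyloxy)oct-1-en-1-yl]cyclopentan-1-one | CCCCC[C@H](O[Si](CC)(CC)CC)/C=C/[C@H]1[C@H](O[Si](C)(C)C(C)(C)C)CC(=O)[C@@H]1CC=C
F4 | step 7 | (2R,3R,4R)-2-allyl-4-[(tert-butyldimethylsilyl)oxy]-3-[(1E,3S)-3-hydroxyoct-1-en-1-yl]cyclopentan-1-one | CCCCC[C@H](O)/C=C/[C@H]1[C@H](O[Si](C)(C)C(C)(C)C)CC(=O)[C@@H]1CC=C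
F5 | step 7 | (1E,3S)-1-{(1R,2R,5R)-2-allyl-5-[(tert-butyldimethylsilyl)oxy]-3-oxocyclopentyl}oct-1-en-3-yl hex-5-enoate | CCCCC[C@H](OC(=O)CCCC=C)/C=C/[C@H]1[C@H](O[Si](C)(C)C(C)(C)C)CC(=O)[C@@H]1CC=C
F0 | step 10 | none | none
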